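The spiro ether is cut by a retro hetero-Diels–Alder reaction into an alkylidene syncarpic acid and (−)-β-pinene, which is traced back through nopinone to a monocyclic cyclohexene. The key step exploits the carbocyclic six-membered ring C1–C6 of the pinane half (pinane numbering: C2 spiro carbon, C6 the CMe2 bridge, C7 the CH2 bridge), where C2 bears oxygen and C6 is quaternary: a copper-catalysed enantioselective [4+2] cycloaddition of the 2-silyloxy diene from mesityl oxide (C3=C2–C1=C6) with an acrylimide (C4=C5–C7) forms C3–C4 and C5–C6 and sets C5. The resulting enol ether then closes the cyclobutane (C1–C7); C5 thereby fixes C1 and, later, C2.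

Key step: step 2

Remark: pinane numbering (C1–C7) is used for the terpene carbons in every step; 3-acryloyl-1,3-oxazolidin-2-one and syncarpic acid are taken as purchasable.

Step 1
Reactants: 1 mesityl oxide (4-methylpent-3-en-2-one)
Product: 2 tert-butyl(dimethyl)[(4-methylpenta-1,3-dien-2-yl)oxy]silane
Conditions: TBSOTf, Et3N, CH2Cl2, 0 °C
Reagents that add atoms: tert-butyldimethylsilyl trifluoromethanesulfonate, CC(C)(C)[Si](C)(C)OS(=O)(=O)C(F)(F)F
Why: Soft enolisation of a methyl ketone (silyl enol ether formation), in which the O-silylated enone is deprotonated by Et3N at the accessible acetyl methyl group and should give the cross-conjugated 2-silyloxy diene; no stereocenter is formed.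

Step 2
Reactants: 2 silyloxy diene; 3 3-acryloyl-1,3-oxazolidin-2-one
Product: 4 3-{[(1R)-4-{[tert-butyl(dimethyl)silyl]oxy}-2,2-dimethylcyclohex-3-en-1-yl]carbonyl}-1,3-oxazolidin-2-one
Conditions: [Cu((R,R)-t-Bu-box)](SbF6)2 (10 mol%; t-Bu-box = 2,2′-(propane-2,2-diyl)bis(4-tert-butyl-4,5-dihydro-1,3-oxazole)), 4 Å molecular sieves, CH2Cl2, −40 → 0 °C
Reagents that add atoms: none
Why: Enantioselective Diels–Alder reaction catalysed by a bis(oxazoline) complex of divalent copper: imide 3 binds the square-planar metal through both carbonyl oxygens in its s-cis form and diene 2 adds across the acrylamide C=C in a strongly asynchronous [4+2], C3 bonding to the β-carbon C4 ahead of C6 bonding to the α-carbon C5 (stepwise limit: Mukaiyama–Michael addition, then collapse of the copper enolate onto the silyloxyallyl cation). The closest known reactions are the copper–bis(oxazoline) Diels–Alder reactions of this imide with acyclic dienes and the Lewis-acid [4+2] reactions of hindered 2-silyloxy dienes that create quaternary carbons. One ring is closed, the cyclohexene C1–C6, by intermolecular [4+2] cycloaddition (in the stepwise limit by attack of C5 on the C6 terminus). The only new stereocenter, C5, is set by the catalyst: a tert-butyl group of the (R,R) ligand covers one face of the bound dienophile, the diene adds to the other, and the (R) configuration should result. The step needs the regiochemistry with the oxygen-bearing C2 1,4 to C5 and the CMe2 carbon next to C5, which the silyloxy group secures by making C3 the nucleophilic terminus. It also needs closure at C6 and not at C2 (cyclobutane), which the tertiary allyl-cation terminus and the reversibility of four-ring closure favour.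

Step 3
Reactants: 4 cycloadduct
Product: 5 [(1R)-4-{[tert-butyl(dimethyl)silyl]oxy}-2,2-dimethylcyclohex-3-en-1-yl]methanol
Conditions: LiBH4, THF, 0 °C → rt
Reagents that add atoms: none
Why: Reductive cleavage of an N-acyl oxazolidinone, in which hydride attacks the lithium-chelated exocyclic carbonyl to give the primary alcohol and free oxazolidinone, while the silyl enol ether is inert to borohydride and C5 is not enolised.

Step 4
Reactants: 5 alcohol
Product: 6 [(1R)-4-{[tert-butyl(dimethyl)silyl]oxy}-2,2-dimethylcyclohex-3-en-1-yl]methyl 4-methylbenzenesulfonate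
Conditions: TsCl, pyridine, DMAP (cat.), CH2Cl2, 0 °C → rt
Reagents that add atoms: 4-methylbenzenesulfonyl chloride, Cc1ccc(cc1)S(=O)(=O)Cl
Why: Sulfonylation of a primary alcohol under buffered conditions that the tert-butyldimethylsilyl enol ether should tolerate; no stereocenter is touched.

Step 5
Reactants: 6 tosylate
Product: 8 (1R,5S)-6,6-dimethylbicyclo[3.1.1]heptan-2-one ((+)-nopinone), via sulfonium enolate 7 (not isolated)
Conditions: TASF [(Me2N)3S+ Me3SiF2−], THF, 0 → 40 °C
Reagents that add atoms: none
Why: Fluoride cleaves the Si–O bond and unveils the enolate only on the C1 side fixed by the cycloaddition (regiospecific enolate generation from a silyl enol ether), and this naked enolate alkylates C7 intramolecularly (4-exo-tet C-alkylation, since O-alkylation would give a bridgehead enol ether); the one-carbon bridge can span C1 and C5 on one face only, so C5 dictates C1.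

Step 6
Reactants: 8 (+)-nopinone
Product: 9 (1S,5S)-6,6-dimethyl-2-methylidenebicyclo[3.1.1]heptane ((−)-β-pinene)
Conditions: Ph3PCH3Br, KOtBu, THF, 0 °C → reflux
Reagents that add atoms: methyltriphenylphosphonium bromide, C[P+](c1ccccc1)(c1ccccc1)c1ccccc1.[Br-]
Why: Wittig methylenation of a hindered bicyclic ketone with the ylide made in the flask; the bridgehead stereocenters cannot epimerise, and the volatile alkene would be carried on as a concentrated solution.

Step 7
Reactants: 9 (−)-β-pinene; 10 syncarpic acid (2,2,4,4-tetramethylcyclohexane-1,3,5-trione); 11 isovaleraldehyde (3-methylbutanal)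
Product: 13 target spiro ether CNP0231252.1, via alkylidene trione 12 (not isolated)
Conditions: ethylenediammonium diacetate (10 mol%), toluene, rt → 80 °C, sealed tube
Reagents that add atoms: none
Why: Domino Knoevenagel condensation and inverse-electron-demand hetero-Diels–Alder reaction, in which the 1-oxadiene 12 adds to the exocyclic alkene with oxygen bonding to the more substituted C2 from the face of the CH2 bridge C7 (away from the CMe2 bridge), which sets C2, and the orientation with bridgehead C1 exo and C3H2 endo (isobutyl outside) should set the isobutyl-bearing carbon as required; the epimer at that carbon from the other orientation would be removed by chromatography.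

Compound list
1 | mesityl oxide (4-methylpent-3-en-2-one) | CC(=O)C=C(C)C | starting material
2 | tert-butyl(dimethyl)[(4-methylpenta-1,3-dien-2-yl)oxy]silane | C=C(O[Si](C)(C)C(C)(C)C)C=C(C)C | intermediate
3 | 3-acryloyl-1,3-oxazolidin-2-one | C=CC(=O)N1CCOC1=O | starting material
4 | 3-{[(1R)-4-{[tert-butyl(dimethyl)silyl]oxy}-2,2-dimethylcyclohex-3-en-1-yl]carbonyl}-1,3-oxazolidin-2-one | CC1(C)[C@H](C(=O)N2CCOC2=O)CCC(O[Si](C)(C)C(C)(C)C)=C1 | intermediate
5 | [(1R)-4-{[tert-butyl(dimethyl)silyl]oxy}-2,2-dimethylcyclohex-3-en-1-yl]methanol | CC1(C)[C@H](CO)CCC(O[Si](C)(C)C(C)(C)C)=C1 | intermediate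
6 | [(1R)-4-{[tert-butyl(dimethyl)silyl]oxy}-2,2-dimethylcyclohex-3-en-1-yl]methyl 4-methylbenzenesulfonate | CC1(C)[C@H](COS(=O)(=O)c2ccc(C)cc2)CCC(O[Si](C)(C)C(C)(C)C)=C1 | intermediate
7 | tris(dimethylamino)sulfonium (4R)-5,5-dimethyl-4-{[(4-methylbenzenesulfonyl)oxy]methyl}cyclohex-1-en-1-olate (enolate towards C1, not isolated) | CN(C)[S+](N(C)C)N(C)C.CC1(C)[C@H](COS(=O)(=O)c2ccc(C)cc2)CCC([O-])=C1 | intermediate
8 | (1R,5S)-6,6-dimethylbicyclo[3.1.1]heptan-2-one, (+)-nopinone | CC1(C)[C@H]2CCC(=O)[C@@H]1C2 | intermediate
9 | (1S,5S)-6,6-dimethyl-2-methylidenebicyclo[3.1.1]heptane, (−)-β-pinene | CC1(C)[C@H]2CCC(=C)[C@@H]1C2 | intermediate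
10 | syncarpic acid (2,2,4,4-tetramethylcyclohexane-1,3,5-trione) | CC1(C)C(=O)CC(=O)C(C)(C)C1=O | starting material
11 | isovaleraldehyde (3-methylbutanal) | CC(C)CC=O | starting material
12 | 2,2,4,4-tetramethyl-6-(3-methylbutylidene)cyclohexane-1,3,5-trione (not isolated) | CC(C)CC=C1C(=O)C(C)(C)C(=O)C(C)(C)C1=O | intermediate
13 | (1R,2R,4′S,5S)-6,6,6′,6′,8′,8′-hexamethyl-4′-(2-methylpropyl)-3′,4′-dihydrospiro[bicyclo[3.1.1]heptane-2,2′-chromene]-5′,7′(6′H,8′H)-dione; ether oxygen on the face of the CH2 bridge, ring CH2 towards the CMe2 bridge, isobutyl cis to pinane C3 across the dihydropyran | CC(C)C[C@H]1C[C@@]2(CC[C@H]3C[C@@H]2C3(C)C)OC2=C1C(=O)C(C)(C)C(=O)C2(C)C | target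

Total step count: 7
Longest linear sequence: 7 steps (1 → 2 → 4 → 5 → 6 → 8 → 9 → 13)

Steps most likely to fail

Step 2. The cis-methyl group on C6 slows a synchronous cycloaddition. The reaction may therefore stop after C3–C4 bond formation (silyl transfer and an open-chain Michael adduct), collapse to a four-membered ring at C2, or close with reduced facial control, and the catalyst may fail to turn over. The fallback replaces catalyst control by auxiliary control with a stoichiometric, more electrophilic cationic aluminium chelate, and sets out from diene 2. Commercial (4S)-4-benzyl-1,3-oxazolidin-2-one is N-acylated with acryloyl chloride (Et3N, DMAP cat., CH2Cl2, 0 °C) to give (4S)-3-acryloyl-4-benzyl-1,3-oxazolidin-2-one F1. F1 is combined with 2 under Et2AlCl (1.4 equiv) in CH2Cl2 at −78 °C; attack on the chelated s-cis imide from the face away from the benzyl group should give (4S)-4-benzyl-3-{[(1R)-4-{[tert-butyl(dimethyl)silyl]oxy}-2,2-dimethylcyclohex-3-en-1-yl]carbonyl}-1,3-oxazolidin-2-one F2, a diastereomer that can be purified to a single isomer. LiBH4 in THF then releases the auxiliary, and the route is rejoined at alcohol 5.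

Step 5. Adventitious water may protonate the naked enolate, and proton transfer would then scramble its regiochemistry (alkylation at C3 instead of C1). The strained four-ring closure may also be slow enough for intermolecular alkylation, fluoride displacement or elimination of the tosylate to compete. The fallback moves to the reversible, thermodynamic enolate manifold of the free ketone and sets out from tosylate 6. Mild acid hydrolysis of the silyl enol ether (1 M HCl, THF, 0 °C) gives [(1R)-2,2-dimethyl-4-oxocyclohexyl]methyl 4-methylbenzenesulfonate F3. NaH in refluxing DME then lets the two sodium enolates equilibrate while ring closure drains the mixture; this is the classical base-mediated closure of this keto tosylate class to the bicyclo[3.1.1]heptan-2-one skeleton. The route is rejoined at (+)-nopinone 8.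

Step 7. The allylic C3–H of β-pinene may enter an Alder-ene reaction with the heterodiene, or a carbonyl-ene reaction with free aldehyde. The acidic triketone may trigger skeletal isomerisation of the pinene at 80 °C, the heterodiene may be consumed by a second molecule of syncarpic acid, and the two orientations of the alkene may be poorly discriminated. The fallback generates the heterodiene by oxidation instead of condensation, under neutral, aldehyde-free conditions and at low stationary concentration, and sets out from 10 and 11. Reductive alkylation (L-proline cat., diethyl 2,6-dimethyl-1,4-dihydropyridine-3,5-dicarboxylate, CH2Cl2, rt) gives 5-hydroxy-2,2,6,6-tetramethyl-4-(3-methylbutyl)cyclohex-4-ene-1,3-dione F4. Oxidative dehydrogenation of F4 (TEMPO, Ag2O, toluene, rt → 50 °C) in the presence of 9 should form alkylidene trione 12 slowly. The route is rejoined at 12, which is trapped by 9 to give 13.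

Further compounds
F1 | step 2 | (4S)-3-acryloyl-4-benzyl-1,3-oxazolidin-2-one | C=CC(=O)N1[C@@H](Cc2ccccc2)COC1=O
F2 | step 2 | (4S)-4-benzyl-3-{[(1R)-4-{[tert-butyl(dimethyl)silyl]oxy}-2,2-dimethylcyclohex-3-en-1-yl]carbonyl}-1,3-oxazolidin-2-one | CC1(C)[C@H](C(=O)N2[C@@H](Cc3ccccc3)COC2=O)CCC(O[Si](C)(C)C(C)(C)C)=C1
F3 | step 5 | [(1R)-2,2-dimethyl-4-oxocyclohexyl]methyl 4-methylbenzenesulfonate | CC1(C)[C@H](COS(=O)(=O)c2ccc(C)cc2)CCC(=O)C1
F4 | step 7 | 5-hydroxy-2,2,6,6-tetramethyl-4-(3-methylbutyl)cyclohex-4-ene-1,3-dione | CC(C)CCC1=C(O)C(C)(C)C(=O)C(C)(C)C1=O
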